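1. Labels: ring A = C1 (fusion CH), C2, C3 (CHOH), C4 (CMe2), C5 (fusion C–OH); ring B = C5, C6, C7, C8 (CHMe), C9 (quaternary), C10 (C=O), C1; chain C9–C11–C12–C13 (butenolide). The strategy rests on the 1,4-relationship of the C10 carbonyl and the C3 oxygen across the C1–C2 bond, with C9 and C4 quaternary, so that a C10 ketone and a C3 methyl ketone can each enolise on one side only.
2. Last skeletal disconnection: C1–C2, made by oxidising the bis-enolate of a ring B cycloheptanone that carries at C5 a silyloxy group and a 3-methyl-2-oxobutan-3-yl arm; this closes ring A as the C3 cyclopentanone.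
3. C5: the C5–C4 bond comes from Mukaiyama–Michael addition and Saegusa–Ito dehydrogenation on a cycloheptenone; the C5–O bond comes from catalyst-controlled reduction at C10, hydroxyl-directed epoxidation and reductive opening of the epoxy ketone.
4. Ring B: asymmetric conjugate methylation–allylation of 2-methylcyclohex-2-en-1-one (C8, C9), then one-carbon Saegusa–Ito ring expansion (C1 inserted); the allyl group becomes the 2-(3-furyl)ethyl chain by ozonolysis, iodination and Negishi coupling.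
5. Ring order: ring B (six-membered ring expanded to seven), then ring A (key step, C1 equilibrated to the trans fusion), then C5-hydroxyl-directed reduction at C3 and the butenolide from the furan (singlet oxygen, NaBH4).

Key step: step 15

Assumption: in the oxazaborolidine reduction of step 6 the quaternary C9 flank of the enone is taken to act as the large substituent, so the (S)-catalyst should give the (10R)-alcohol; if the sense proves opposite, the (R)-catalyst is used.

Step 1
Reactants: 1 2-methylcyclohex-2-en-1-one; 2 allyl bromide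
Product: 4 (2S,3R)-2,3-dimethyl-2-(prop-2-en-1-yl)cyclohexan-1-one, via magnesium enolate 3 (not isolated)
Conditions: MeMgBr, Cu(OTf)2 (3 mol %), chiral imidazolinium NHC precursor (4 mol %, enantiomer that gives 3R), Et2O, 0 °C; then 2, DMPU, −30 → 25 °C
Reagents that add atoms: methylmagnesium bromide, C[Mg]Br
Why: Copper-catalysed asymmetric conjugate addition sets C8 under ligand control, and the magnesium enolate is then allylated anti to the new C8 methyl, which fixes quaternary C9 with the two methyls cis (tandem conjugate addition–enolate alkylation).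

Step 2
Reactants: 4 (2S,3R)-2,3-dimethyl-2-(prop-2-en-1-yl)cyclohexan-1-one
Product: 5 {[(5R,6S)-5,6-dimethyl-6-(prop-2-en-1-yl)cyclohex-1-en-1-yl]oxy}trimethylsilane
Conditions: Me3SiOTf, Et3N, CH2Cl2, 0 °C
Reagents that add atoms: trimethylsilyl trifluoromethanesulfonate, C[Si](C)(C)OS(=O)(=O)C(F)(F)F
Why: Soft enolisation to the silyl enol ether, which can form on one side only because C9 carries no hydrogen.

Step 3
Reactants: 5 {[(5R,6S)-5,6-dimethyl-6-(prop-2-en-1-yl)cyclohex-1-en-1-yl]oxy}trimethylsilane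
Product: 6 trimethyl{[(2S,3R)-2,3-dimethyl-2-(prop-2-en-1-yl)bicyclo[4.1.0]heptan-1-yl]oxy}silane
Conditions: Et2Zn, CH2I2, CH2Cl2, 0 → 25 °C
Reagents that add atoms: diiodomethane, ICI
Why: Furukawa–Simmons–Smith cyclopropanation, in which the electron-rich silyl enol ether should react far faster than the monosubstituted allyl alkene; the cyclopropane stereocentres are not controlled and are lost in step 4.

Step 4
Reactants: 6 trimethyl{[(2S,3R)-2,3-dimethyl-2-(prop-2-en-1-yl)bicyclo[4.1.0]heptan-1-yl]oxy}silane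
Product: 8 (6R,7S)-6,7-dimethyl-7-(prop-2-en-1-yl)cyclohept-2-en-1-one, via beta-chloro ketone 7 (not isolated)
Conditions: FeCl3, DMF, 0 °C; then NaOAc, MeOH, 65 °C
Reagents that add atoms: none
Why: Saegusa–Ito ring expansion, in which one-electron oxidation by FeCl3 cleaves the internal cyclopropane bond to a ring-expanded beta-keto radical that takes up chlorine at C5, and NaOAc then eliminates HCl to the conjugated cycloheptenone with the inserted carbon as C1.

Step 5
Reactants: 8 (6R,7S)-6,7-dimethyl-7-(prop-2-en-1-yl)cyclohept-2-en-1-one; 9 1-methoxy-2-methyl-1-[(trimethylsilyl)oxy]prop-1-ene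
Product: 11 methyl 2-[(4S,5R)-4,5-dimethyl-3-oxo-4-(prop-2-en-1-yl)cyclohept-1-en-1-yl]-2-methylpropanoate, via silyl enol ether 10 (not isolated)
Conditions: 9, Tf2NH (1 mol %), CH2Cl2, −78 °C; Et3N, concentrate; then Pd(OAc)2 (1.1 equiv), MeCN, 25 °C
Reagents that add atoms: none
Why: Mukaiyama–Michael addition of the ketene silyl acetal forms C5–C4 and returns the C10 silyl enol ether, which divalent palladium dehydrogenates (Saegusa–Ito oxidation); only C1 bears alpha-hydrogens, so the double bond can only return as C1=C5, and the C5 centre of the adduct is erased.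

Step 6
Reactants: 11 methyl 2-[(4S,5R)-4,5-dimethyl-3-oxo-4-(prop-2-en-1-yl)cyclohept-1-en-1-yl]-2-methylpropanoate
Product: 12 methyl 2-[(3R,4S,5R)-3-hydroxy-4,5-dimethyl-4-(prop-2-en-1-yl)cyclohept-1-en-1-yl]-2-methylpropanoate
Conditions: (S)-2-methyl-CBS-oxazaborolidine (0.2 equiv), catecholborane, toluene, −78 °C
Reagents that add atoms: none
Why: Corey–Bakshi–Shibata reduction, in which catalyst-controlled 1,2-hydride delivery sets C10 as R (hydroxyl on the face of the C9 allyl group), while catecholborane at low temperature should leave the ester and both alkenes untouched.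

Step 7
Reactants: 12 methyl 2-[(3R,4S,5R)-3-hydroxy-4,5-dimethyl-4-(prop-2-en-1-yl)cyclohept-1-en-1-yl]-2-methylpropanoate
Product: 14 3-[(3R,4S,5R)-3-hydroxy-4,5-dimethyl-4-(prop-2-en-1-yl)cyclohept-1-en-1-yl]-3-methylbutan-2-one, via alpha-silyl ketone 13 (not isolated)
Conditions: Me3SiCH2Li (3.5 equiv), THF/pentane, 0 → 25 °C; then MeOH, 25 °C
Reagents that add atoms: (trimethylsilyl)methyllithium, [Li]C[Si](C)(C)C
Why: Ester to methyl ketone by acyl substitution with Me3SiCH2Li, where the adduct collapses to an alpha-silyl ketone whose enolate resists a second addition and methanol then removes silicon; the C10 alkoxide lies trans to the side chain across C1=C5 and cannot lactonise.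

Step 8
Reactants: 14 3-[(3R,4S,5R)-3-hydroxy-4,5-dimethyl-4-(prop-2-en-1-yl)cyclohept-1-en-1-yl]-3-methylbutan-2-one
Product: 15 3-[(1S,2S,3S,4R,7S)-2-hydroxy-3,4-dimethyl-3-(prop-2-en-1-yl)-8-oxabicyclo[5.1.0]octan-7-yl]-3-methylbutan-2-one
Conditions: VO(acac)2 (5 mol %), t-BuOOH, CH2Cl2, 0 → 25 °C
Reagents that add atoms: tert-butyl hydroperoxide, CC(C)(C)OO
Why: Hydroxyl-directed epoxidation, in which the vanadate ester of a cyclohept-2-enol delivers oxygen to the alkene face syn to the C10 hydroxyl, setting C1 and C5 with the C5–O bond on the face of the C9 allyl group; the isolated allyl alkene and the ketone should not react.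

Step 9
Reactants: 15 3-[(1S,2S,3S,4R,7S)-2-hydroxy-3,4-dimethyl-3-(prop-2-en-1-yl)-8-oxabicyclo[5.1.0]octan-7-yl]-3-methylbutan-2-one
Product: 16 (1R,3S,4R,7S)-3,4-dimethyl-7-(3-methyl-2-oxobutan-3-yl)-3-(prop-2-en-1-yl)-8-oxabicyclo[5.1.0]octan-2-one
Conditions: Dess–Martin periodinane, NaHCO3, CH2Cl2, 0 → 25 °C
Reagents that add atoms: none
Why: Dess–Martin oxidation of the secondary C10 alcohol to the alpha,beta-epoxy ketone under buffered conditions that leave the epoxide intact.

Step 10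
Reactants: 16 (1R,3S,4R,7S)-3,4-dimethyl-7-(3-methyl-2-oxobutan-3-yl)-3-(prop-2-en-1-yl)-8-oxabicyclo[5.1.0]octan-2-one
Product: 17 (3R,6R,7S)-3-hydroxy-6,7-dimethyl-3-(3-methyl-2-oxobutan-3-yl)-7-(prop-2-en-1-yl)cycloheptan-1-one
Conditions: SmI2 (2.2 equiv), THF/MeOH, −90 °C; pH 7 buffer
Reagents that add atoms: none
Why: Reductive opening of an alpha,beta-epoxy ketone with SmI2, in which the C10 ketyl cleaves only the C1–O bond, so the C5–O bond keeps its configuration and the tertiary aldol is released without base; the isolated ketone and alkene should be inert at this temperature.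

Step 11
Reactants: 17 (3R,6R,7S)-3-hydroxy-6,7-dimethyl-3-(3-methyl-2-oxobutan-3-yl)-7-(prop-2-en-1-yl)cycloheptan-1-one
Product: 18 (3R,6R,7S)-6,7-dimethyl-3-(3-methyl-2-oxobutan-3-yl)-7-(prop-2-en-1-yl)-3-[(trimethylsilyl)oxy]cycloheptan-1-one
Conditions: 1-(trimethylsilyl)imidazole, CH2Cl2, 25–40 °C
Reagents that add atoms: 1-(trimethylsilyl)imidazole, C[Si](C)(C)n1ccnc1
Why: Silylation of the hindered tertiary alcohol with a reagent that does not enolise the ketones; the silyl ether blocks retro-aldol cleavage in the following steps.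

Step 12
Reactants: 18 (3R,6R,7S)-6,7-dimethyl-3-(3-methyl-2-oxobutan-3-yl)-7-(prop-2-en-1-yl)-3-[(trimethylsilyl)oxy]cycloheptan-1-one
Product: 20 (3R,6R,7S)-7-(2-hydroxyethyl)-6,7-dimethyl-3-(3-methyl-2-oxobutan-3-yl)-3-[(trimethylsilyl)oxy]cycloheptan-1-one, via aldehyde 19 (not isolated)
Conditions: O3, CH2Cl2, −78 °C; PPh3, −78 → 25 °C; then NaBH4, EtOH, −78 °C
Reagents that add atoms: ozone, [O-][O+]=O
Why: Ozonolysis of the only alkene with reductive work-up, then aldehyde-selective borohydride reduction at low temperature, both ketones being flanked by quaternary carbons and much slower to react.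

Step 13
Reactants: 20 (3R,6R,7S)-7-(2-hydroxyethyl)-6,7-dimethyl-3-(3-methyl-2-oxobutan-3-yl)-3-[(trimethylsilyl)oxy]cycloheptan-1-one
Product: 21 (3R,6R,7S)-7-(2-iodoethyl)-6,7-dimethyl-3-(3-methyl-2-oxobutan-3-yl)-3-[(trimethylsilyl)oxy]cycloheptan-1-one
Conditions: PPh3, I2, imidazole, CH2Cl2, 0 °C
Reagents that add atoms: iodine, II
Why: Appel-type iodination of the primary alcohol by SN2 displacement of the oxyphosphonium group, with imidazole buffering the acid so that the tertiary silyl ether should survive.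

Step 14
Reactants: 21 (3R,6R,7S)-7-(2-iodoethyl)-6,7-dimethyl-3-(3-methyl-2-oxobutan-3-yl)-3-[(trimethylsilyl)oxy]cycloheptan-1-one; 22 3-bromofuran
Product: 24 (3R,6R,7S)-7-[2-(furan-3-yl)ethyl]-6,7-dimethyl-3-(3-methyl-2-oxobutan-3-yl)-3-[(trimethylsilyl)oxy]cycloheptan-1-one, via alkylzinc iodide 23 (not isolated)
Conditions: Zn dust, LiCl, THF, 40 °C; then 22, Pd(OAc)2 (2 mol %), SPhos (4 mol %), THF, 25 → 50 °C
Reagents that add atoms: none
Why: Negishi coupling, in which zinc insertion into the primary C–I bond gives an alkylzinc iodide that tolerates both ketones, and zerovalent palladium joins C12 to C3 of the furan.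

Step 15
Reactants: 24 (3R,6R,7S)-7-[2-(furan-3-yl)ethyl]-6,7-dimethyl-3-(3-methyl-2-oxobutan-3-yl)-3-[(trimethylsilyl)oxy]cycloheptan-1-one
Product: 27 (3aR,5S,6R,8aR)-5-[2-(furan-3-yl)ethyl]-1,1,5,6-tetramethyl-8a-[(trimethylsilyl)oxy]octahydroazulene-2,4-dione, via dilithium bis-enolate 25 (not isolated), via cis-fused diketone 26 (not isolated)
Conditions: LiN(i-Pr)2 (2.3 equiv), THF, −78 °C (24 added to the base, 0.01 M); CuCl2 (2.3 equiv), DMF, −78 → −20 °C; aq. NH4Cl; then DBU (0.3 equiv), CH2Cl2, 25 °C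
Reagents that add atoms: none
Why: Double deprotonation gives the bis-enolate at C1 and C2, the only possible sites because C9 and C4 bear no hydrogen, and divalent copper oxidises one enolate to an alpha-keto radical that bonds to the other enolate carbon, a second one-electron oxidation completing C1–C2. The closest known reaction type is the intramolecular oxidative coupling of ketone dienolates with CuCl2 or FeCl3 to cyclic 1,4-diketones. Ring A closes in a 5-exo-trig sense, C2 attacking C1 of the ring B enolate with C10 outside the new ring. The two-atom tether can reach only the face of C1 syn to C4, so the kinetic product is expected to be the cis-fused C1 epimer, and DBU then equilibrates C1 through the C10 enolate to the trans-fused ketone, expected to be the more stable epimer because angularly substituted trans-fused five–seven ketones usually are and the target carries this enolisable centre in that configuration. The step needs ring closure to beat intermolecular coupling (inverse addition, high dilution), and the C10 enolate must neither expel nor accept the C5 silyl group (−78 °C); no other coupling site exists.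

Step 16
Reactants: 27 (3aR,5S,6R,8aR)-5-[2-(furan-3-yl)ethyl]-1,1,5,6-tetramethyl-8a-[(trimethylsilyl)oxy]octahydroazulene-2,4-dione
Product: 28 (3aR,5S,6R,8aR)-5-[2-(furan-3-yl)ethyl]-8a-hydroxy-1,1,5,6-tetramethyloctahydroazulene-2,4-dione
Conditions: HF·pyridine, pyridine, THF, 0 °C
Reagents that add atoms: none
Why: Fluoride cleavage of the tertiary trimethylsilyl ether under buffered, non-basic conditions that should avoid retro-aldol opening of the beta-hydroxy diketone.

Step 17
Reactants: 28 (3aR,5S,6R,8aR)-5-[2-(furan-3-yl)ethyl]-8a-hydroxy-1,1,5,6-tetramethyloctahydroazulene-2,4-dione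
Product: 29 (2R,3aR,5S,6R,8aR)-5-[2-(furan-3-yl)ethyl]-2,8a-dihydroxy-1,1,5,6-tetramethyloctahydroazulen-4(1H)-one
Conditions: Me4NBH(OAc)3, MeCN/AcOH (1:1), −30 °C
Reagents that add atoms: none
Why: Evans–Saksena directed reduction, in which the C5 hydroxyl exchanges onto boron and delivers hydride to the face of the C3 carbonyl on its own side, so the new hydroxyl is anti to C5–OH (3R); C10, between quaternary C9 and tertiary C1, is expected to react much more slowly.

Step 18
Reactants: 29 (2R,3aR,5S,6R,8aR)-5-[2-(furan-3-yl)ethyl]-2,8a-dihydroxy-1,1,5,6-tetramethyloctahydroazulen-4(1H)-one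
Product: 31 (2R,3aR,5S,6R,8aR)-2,8a-dihydroxy-5-[2-(2-hydroxy-5-oxo-2,5-dihydrofuran-3-yl)ethyl]-1,1,5,6-tetramethyloctahydroazulen-4(1H)-one, via furan endoperoxide 30 (not isolated)
Conditions: O2, hν, rose bengal (cat.), i-Pr2NEt, CH2Cl2, −78 °C
Reagents that add atoms: oxygen, O=O
Why: Singlet-oxygen [4+2] cycloaddition to the furan, then base-induced Kornblum–DeLaMare-type fragmentation of the endoperoxide, the hindered amine removing the bridgehead hydrogen remote from the alkyl group so that the lactone carbonyl ends up distal to the side chain.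

Step 19
Reactants: 31 (2R,3aR,5S,6R,8aR)-2,8a-dihydroxy-5-[2-(2-hydroxy-5-oxo-2,5-dihydrofuran-3-yl)ethyl]-1,1,5,6-tetramethyloctahydroazulen-4(1H)-one
Product: 33 (2R,3aR,5S,6R,8aR)-2,8a-dihydroxy-1,1,5,6-tetramethyl-5-[2-(5-oxo-2,5-dihydrofuran-3-yl)ethyl]octahydroazulen-4(1H)-one, via hydroxy carboxylate 32 (not isolated)
Conditions: NaBH4, EtOH, 0 °C; then 1 M HCl to pH 3
Reagents that add atoms: none
Why: Borohydride reduction of the masked aldehyde (open form of the hydroxybutenolide) to the (Z)-hydroxy carboxylate, which lactonises on acidification to the 4-substituted furan-2(5H)-one; the hindered C10 ketone is expected to survive the short exposure at 0 °C.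

Compound list
1 | 2-methylcyclohex-2-en-1-one | CC1=CCCCC1=O | starting material
2 | allyl bromide (3-bromoprop-1-ene) | C=CCBr | starting material
3 | bromomagnesium (3R)-2,3-dimethylcyclohex-1-en-1-olate | C[C@@H]1CCCC(O[Mg]Br)=C1C | intermediate
4 | (2S,3R)-2,3-dimethyl-2-(prop-2-en-1-yl)cyclohexan-1-one | C[C@@H]1CCCC(=O)[C@@]1(C)CC=C | intermediate
5 | {[(5R,6S)-5,6-dimethyl-6-(prop-2-en-1-yl)cyclohex-1-en-1-yl]oxy}trimethylsilane | C[C@@H]1CCC=C(O[Si](C)(C)C)[C@@]1(C)CC=C | intermediate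
6 | trimethyl{[(2S,3R)-2,3-dimethyl-2-(prop-2-en-1-yl)bicyclo[4.1.0]heptan-1-yl]oxy}silane (cyclopropane face not controlled) | C[C@@H]1CCC2CC2(O[Si](C)(C)C)[C@@]1(C)CC=C | intermediate
7 | (2S,3R)-6-chloro-2,3-dimethyl-2-(prop-2-en-1-yl)cycloheptan-1-one (C6 epimers) | C[C@@H]1CCC(Cl)CC(=O)[C@@]1(C)CC=C | intermediate
8 | (6R,7S)-6,7-dimethyl-7-(prop-2-en-1-yl)cyclohept-2-en-1-one | C[C@@H]1CCC=CC(=O)[C@@]1(C)CC=C | intermediate
9 | 1-methoxy-2-methyl-1-[(trimethylsilyl)oxy]prop-1-ene | CC(C)=C(OC)O[Si](C)(C)C | starting material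
10 | methyl 2-methyl-2-{(4S,5R)-4,5-dimethyl-4-(prop-2-en-1-yl)-3-[(trimethylsilyl)oxy]cyclohept-2-en-1-yl}propanoate (C1 epimers) | C[C@@H]1CCC(C(C)(C)C(=O)OC)C=C(O[Si](C)(C)C)[C@@]1(C)CC=C | intermediate
11 | methyl 2-[(4S,5R)-4,5-dimethyl-3-oxo-4-(prop-2-en-1-yl)cyclohept-1-en-1-yl]-2-methylpropanoate | C[C@@H]1CCC(C(C)(C)C(=O)OC)=CC(=O)[C@@]1(C)CC=C | intermediate
12 | methyl 2-[(3R,4S,5R)-3-hydroxy-4,5-dimethyl-4-(prop-2-en-1-yl)cyclohept-1-en-1-yl]-2-methylpropanoate | C[C@@H]1CCC(C(C)(C)C(=O)OC)=C[C@@H](O)[C@@]1(C)CC=C | intermediate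
13 | 3-[(3R,4S,5R)-3-hydroxy-4,5-dimethyl-4-(prop-2-en-1-yl)cyclohept-1-en-1-yl]-3-methyl-1-(trimethylsilyl)butan-2-one | C[C@@H]1CCC(C(C)(C)C(=O)C[Si](C)(C)C)=C[C@@H](O)[C@@]1(C)CC=C | intermediate
14 | 3-[(3R,4S,5R)-3-hydroxy-4,5-dimethyl-4-(prop-2-en-1-yl)cyclohept-1-en-1-yl]-3-methylbutan-2-one | C[C@@H]1CCC(C(C)(C)C(C)=O)=C[C@@H](O)[C@@]1(C)CC=C | intermediate
15 | 3-[(1S,2S,3S,4R,7S)-2-hydroxy-3,4-dimethyl-3-(prop-2-en-1-yl)-8-oxabicyclo[5.1.0]octan-7-yl]-3-methylbutan-2-one (epoxide oxygen cis to the hydroxyl) | C[C@@H]1CC[C@@]2(C(C)(C)C(C)=O)O[C@H]2[C@@H](O)[C@@]1(C)CC=C | intermediate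
16 | (1R,3S,4R,7S)-3,4-dimethyl-7-(3-methyl-2-oxobutan-3-yl)-3-(prop-2-en-1-yl)-8-oxabicyclo[5.1.0]octan-2-one | C[C@@H]1CC[C@@]2(C(C)(C)C(C)=O)O[C@H]2C(=O)[C@@]1(C)CC=C | intermediate
17 | (3R,6R,7S)-3-hydroxy-6,7-dimethyl-3-(3-methyl-2-oxobutan-3-yl)-7-(prop-2-en-1-yl)cycloheptan-1-one | C[C@@H]1CC[C@](O)(C(C)(C)C(C)=O)CC(=O)[C@@]1(C)CC=C | intermediate
18 | (3R,6R,7S)-6,7-dimethyl-3-(3-methyl-2-oxobutan-3-yl)-7-(prop-2-en-1-yl)-3-[(trimethylsilyl)oxy]cycloheptan-1-one | C[C@@H]1CC[C@](O[Si](C)(C)C)(C(C)(C)C(C)=O)CC(=O)[C@@]1(C)CC=C | intermediate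
19 | 2-{(1S,2R,5R)-1,2-dimethyl-5-(3-methyl-2-oxobutan-3-yl)-7-oxo-5-[(trimethylsilyl)oxy]cycloheptyl}acetaldehyde | C[C@@H]1CC[C@](O[Si](C)(C)C)(C(C)(C)C(C)=O)CC(=O)[C@@]1(C)CC=O | intermediate
20 | (3R,6R,7S)-7-(2-hydroxyethyl)-6,7-dimethyl-3-(3-methyl-2-oxobutan-3-yl)-3-[(trimethylsilyl)oxy]cycloheptan-1-one | C[C@@H]1CC[C@](O[Si](C)(C)C)(C(C)(C)C(C)=O)CC(=O)[C@@]1(C)CCO | intermediate
21 | (3R,6R,7S)-7-(2-iodoethyl)-6,7-dimethyl-3-(3-methyl-2-oxobutan-3-yl)-3-[(trimethylsilyl)oxy]cycloheptan-1-one | C[C@@H]1CC[C@](O[Si](C)(C)C)(C(C)(C)C(C)=O)CC(=O)[C@@]1(C)CCI | intermediate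
22 | 3-bromofuran | Brc1ccoc1 | starting material
23 | {2-[(1S,2R,5R)-1,2-dimethyl-5-(3-methyl-2-oxobutan-3-yl)-7-oxo-5-[(trimethylsilyl)oxy]cycloheptyl]ethyl}zinc iodide | C[C@@H]1CC[C@](O[Si](C)(C)C)(C(C)(C)C(C)=O)CC(=O)[C@@]1(C)CC[Zn]I | intermediate
24 | (3R,6R,7S)-7-[2-(furan-3-yl)ethyl]-6,7-dimethyl-3-(3-methyl-2-oxobutan-3-yl)-3-[(trimethylsilyl)oxy]cycloheptan-1-one | C[C@@H]1CC[C@](O[Si](C)(C)C)(C(C)(C)C(C)=O)CC(=O)[C@@]1(C)CCc1ccoc1 | intermediate
25 | dilithium bis-enolate of 24 (C10–OLi with C10=C1; C3–OLi with C3=C2) | C[C@@H]1CC[C@](O[Si](C)(C)C)(C(C)(C)C(=C)O[Li])C=C(O[Li])[C@@]1(C)CCc1ccoc1 | intermediate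
26 | (3aS,5S,6R,8aR)-5-[2-(furan-3-yl)ethyl]-1,1,5,6-tetramethyl-8a-[(trimethylsilyl)oxy]octahydroazulene-2,4-dione (cis-fused) | C[C@@H]1CC[C@@]2(O[Si](C)(C)C)[C@H](CC(=O)C2(C)C)C(=O)[C@@]1(C)CCc1ccoc1 | intermediate
27 | (3aR,5S,6R,8aR)-5-[2-(furan-3-yl)ethyl]-1,1,5,6-tetramethyl-8a-[(trimethylsilyl)oxy]octahydroazulene-2,4-dione (trans-fused) | C[C@@H]1CC[C@@]2(O[Si](C)(C)C)[C@@H](CC(=O)C2(C)C)C(=O)[C@@]1(C)CCc1ccoc1 | intermediate
28 | (3aR,5S,6R,8aR)-5-[2-(furan-3-yl)ethyl]-8a-hydroxy-1,1,5,6-tetramethyloctahydroazulene-2,4-dione | C[C@@H]1CC[C@@]2(O)[C@@H](CC(=O)C2(C)C)C(=O)[C@@]1(C)CCc1ccoc1 | intermediate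
29 | (2R,3aR,5S,6R,8aR)-5-[2-(furan-3-yl)ethyl]-2,8a-dihydroxy-1,1,5,6-tetramethyloctahydroazulen-4(1H)-one | C[C@@H]1CC[C@@]2(O)[C@@H](C[C@@H](O)C2(C)C)C(=O)[C@@]1(C)CCc1ccoc1 | intermediate
30 | 2,5-endoperoxide of the furan ring of 29 (5-alkyl-2,3,7-trioxabicyclo[2.2.1]hept-5-ene; bridgehead epimers) | C[C@@H]1CC[C@@]2(O)[C@@H](C[C@@H](O)C2(C)C)C(=O)[C@@]1(C)CCC1=CC2OOC1O2 | intermediate
31 | (2R,3aR,5S,6R,8aR)-2,8a-dihydroxy-5-[2-(2-hydroxy-5-oxo-2,5-dihydrofuran-3-yl)ethyl]-1,1,5,6-tetramethyloctahydroazulen-4(1H)-one (hemiacetal epimers) | C[C@@H]1CC[C@@]2(O)[C@@H](C[C@@H](O)C2(C)C)C(=O)[C@@]1(C)CCC1=CC(=O)OC1O | intermediate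
32 | sodium (2Z)-4-hydroxy-3-{2-[(2R,3aR,5S,6R,8aR)-2,8a-dihydroxy-1,1,5,6-tetramethyl-4-oxodecahydroazulen-5-yl]ethyl}but-2-enoate | C[C@@H]1CC[C@@]2(O)[C@@H](C[C@@H](O)C2(C)C)C(=O)[C@@]1(C)CC/C(CO)=C/C(=O)[O-].[Na+] | intermediate
33 | (2R,3aR,5S,6R,8aR)-2,8a-dihydroxy-1,1,5,6-tetramethyl-5-[2-(5-oxo-2,5-dihydrofuran-3-yl)ethyl]octahydroazulen-4(1H)-one | C[C@@H]1CC[C@@]2(O)[C@@H](C[C@@H](O)C2(C)C)C(=O)[C@@]1(C)CCC1=CC(=O)OC1 | target

Total step count: 19
Longest linear sequence: 19 steps (1 → 33); 2, 9 and 22 are purchased reagents that enter this line.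

Steps most likely to fail

Step 15. The ring B enolate may expel the C5 silyloxy group or take the silyl group onto its own oxygen before it is oxidised. Intermolecular coupling may compete with ring closure. The base equilibration at C1 may stop short of the trans fusion or trigger beta-elimination. Fallback: starting again from 24, both enolates are trapped as they form (LiN(i-Pr)2 with Me3SiCl present, THF, −78 °C) to give the bis(trimethylsilyl enol ether) F1. F1 is oxidised with (NH4)2Ce(NO3)6 and NaHCO3 in MeCN at −10 °C. One-electron oxidation of one silyl enol ether gives a radical cation that is captured by the second, and loss of both silyl groups gives the 1,4-diketone. This is a known route from silyl bis-enol ethers to 1,4-diketones, and it avoids a long-lived lithium enolate beta to the silyloxy group. The route is rejoined at cis-fused diketone 26, which is equilibrated with DBU to 27 as in step 15.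

Step 6. Hydride delivery to the hindered enone may be slow, or may occur with poor or reversed facial selectivity at C10, which would carry the wrong configuration on to C5 in step 8. Fallback: from 11, a Luche reduction (NaBH4, CeCl3·7H2O, MeOH, −78 °C) is run without a chiral catalyst and the two C10 epimers are separated by chromatography. Alcohol 12 goes on, and the C10-epimeric allylic alcohol F2 is oxidised back to 11 with MnO2 and recycled. The route is rejoined at 12.

Step 17. Ligand exchange at the hindered tertiary hydroxyl may be slow, so that hydride arrives intermolecularly from the open face (syn diol), or the boron-bound hydride may also reach C10. Fallback: from 28, the tertiary hydroxyl is silylated with i-Pr2SiHCl (imidazole, DMF) to the hydridosilyl ether F3. SnCl4 (CH2Cl2, −80 °C) then activates the ring A carbonyl, and the tethered Si–H delivers hydride to its face on the side of the C5 oxygen (intramolecular hydrosilylation of a beta-silyloxy ketone). The short O–Si–H tether and the isopropyl groups are expected to favour the cyclopentanone over C10. Aqueous work-up leaves the C3 alcohol with C5 still silylated, silanol F4, and HF·pyridine removes the silicon. The route is rejoined at 29.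

Further compounds
F1 | step 15 | bis(trimethylsilyl enol ether) of 24 (C10–OSiMe3 with C10=C1; C3–OSiMe3 with C3=C2; C5–OSiMe3 kept) | C[C@@H]1CC[C@](O[Si](C)(C)C)(C(C)(C)C(=C)O[Si](C)(C)C)C=C(O[Si](C)(C)C)[C@@]1(C)CCc1ccoc1
F2 | step 6 | methyl 2-[(3S,4S,5R)-3-hydroxy-4,5-dimethyl-4-(prop-2-en-1-yl)cyclohept-1-en-1-yl]-2-methylpropanoate | C[C@@H]1CCC(C(C)(C)C(=O)OC)=C[C@H](O)[C@@]1(C)CC=C
F3 | step 17 | (3aR,5S,6R,8aR)-8a-{[di(propan-2-yl)silyl]oxy}-5-[2-(furan-3-yl)ethyl]-1,1,5,6-tetramethyloctahydroazulene-2,4-dione | C[C@@H]1CC[C@@]2(O[SiH](C(C)C)C(C)C)[C@@H](CC(=O)C2(C)C)C(=O)[C@@]1(C)CCc1ccoc1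
F4 | step 17 | (2R,3aR,5S,6R,8aR)-5-[2-(furan-3-yl)ethyl]-2-hydroxy-8a-{[hydroxydi(propan-2-yl)silyl]oxy}-1,1,5,6-tetramethyloctahydroazulen-4(1H)-one | C[C@@H]1CC[C@@]2(O[Si](O)(C(C)C)C(C)C)[C@@H](C[C@@H](O)C2(C)C)C(=O)[C@@]1(C)CCc1ccoc1
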